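The earlier runs and the new flask were generated by integration with constants of no real substance, and the scatter is random.

At 80 min, each millimole of substrate charged stands in one of three entries of a ledger: still there, product, or a toll of substrate gone without product. Substrate is the limiting reagent, with 36.0 mM of partner against at most 24 mM of substrate.

| setting | delta | zeta | beta | east | south-east | south | north-west |
|---|---|---|---|---|---|---|---|
| substrate | 24 mM | 24 mM | 20 mM | 15 mM | 24 mM | 15 mM | 24 mM |
| partner | 36 mM | 36 mM | 36 mM | 36.0 mM | 36.0 mM | 36.0 mM | 36.0 mM |
| initiator | 1.3 mM | 2.7 mM | 2.4 mM | 2.4 mM | 2.4 mM | 4.0 mM | 4.0 mM |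
| remark | run made earlier | run made earlier | run made earlier |  |  |  |  |
| time |  |  |  | 80 min | 80 min | 80 min | 80 min |

- delta (time / min: product / %, substrate / %): 5.00: 5.1, 93.5; 15.0: 14.9, 82.9; 25.0: 22.4, 73.0; 40.0: 32.7, 63.4
- zeta (time / min: product / %, substrate / %): 3.00: 6.1, 95.0; 8.00: 10.6, 85.0; 15.0: 22.3, 74.1; 40.0: 44.3, 45.9
- beta (time / min: product / %, substrate / %): 5.00: 11.0, 88.9; 15.0: 24.0, 69.6; 25.0: 35.2, 57.5; 40.0: 51.3, 38.3

(readings scatter by 1 percentage point)

1. ranking by amount of product, in percent of the substrate charged, from high to low, at 80 min (east / south-east / south / north-west)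
2. the amount of product, in percent of the substrate charged of the flask you put first, at 80 min
3. the amount of product, in percent of the substrate charged of the flask you put last, at 80 min

This reckoning is ours. At 40.0 min, the gap left by substrate and product, per millimole of initiator charged, reads 0.720 in delta, 0.871 in zeta and 0.867 in beta. Their mean over that time is the toll rate 0.0205 min⁻¹, so we replace the toll's curve by a straight line:

toll = w · c(initiator) · running time

Beta used 12.3 mM of substrate by 40.0 min, and we scale that with the root of initiator. Its mean use fell from 0.405 mM min⁻¹ to 0.250 mM min⁻¹, and we square that ratio to get 0.382, our estimate of the use from 40.0 min to 80 min against the use up to 40.0 min.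

East: substrate lasts 50.6 min, toll 2.49 mM, product 83.4%

South: substrate lasts 37.7 min, toll 3.09 mM, product 79.4%

North-west: used 22.0 mM, toll 6.55 mM, product 64.4%

South-east: used 17.0 mM, toll 3.93 mM, product 54.5%

The forecast ranks east > north-west > south > south-east, with 83% on top (76% to 88%) and 61% last (54% to 66%), and it reasons that “each initiator seems to consume one substrate”. It differs from ours in the places of south and north-west, and in a higher last value.

The flasks give east > south > north-west > south-east, with 83.4% and 61.4%.

    initiator → 2 initiating radical (k = 2.20 × 10⁻⁴ s⁻¹)
    substrate + initiating radical → capped initiator + first chain carrier (k = 7300 L mol⁻¹ s⁻¹)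
    partner + first chain carrier → product + second chain carrier (k = 300 L mol⁻¹ s⁻¹)
    substrate + second chain carrier → released group + first chain carrier (k = 100 L mol⁻¹ s⁻¹)
    2 first chain carrier → ended chains (k = 1.50 × 10⁶ L mol⁻¹ s⁻¹)
    partner ⇌ dormant form (K = 2.00, k = 1.00 × 10⁻⁴ s⁻¹)

South-east's books close at 80 min with substrate 25.6%, product 61.4% and ended chains 13.0%, each counted as two, and beside them stands 3.13 mM of capped initiator, against 3.12 mM of substrate in that last entry. The toll rate gave 3.93 mM there, so the straight line stands above the curve, and the capped initiator is 0.796 of it.

In a neighbour flask, like east but with 0.96 mM of initiator, the toll rate gives 1.57 mM at 80 min, and with that same ratio 1.25 mM. The computed flask holds 1.25 mM of capped initiator, with product at 68.8%.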